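## Retrosynthetic overview

1. Target ⇒ protected macrocyclic core: the three esters go on one at a time (isobutyrate, acetate, hydroxybutanoate) and two silyl ethers fall last.
2. Ten-membered ring ⇒ open-chain iodoalkene aldehyde: closure by intramolecular Nozaki–Hiyama–Kishi addition at the bond between the carbinol carbon and the ring alkene, then oxidation and CBS reduction to set the carbinol.
3. Oxirane ⇒ Z-allylic alcohol (Sharpless epoxidation on the open chain) ⇒ Still–Gennari olefination of a β-branched aldehyde with an α-branched phosphonate carrying the E-iodoalkene (from but-3-yn-1-ol via ynoate hydrostannation).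
4. Key C–C bond: intermolecular organocatalytic Michael addition of dimethyl malonate to (E)-5-(PMB-oxy)pent-2-enal. It joins the five-carbon ring segment to the carbon of the future 3-acetoxyprop-1-en-2-yl group and sets the one ring stereocentre that bears no oxygen.
5. Side-chain acid ⇒ Evans syn aldol. Ring order: oxirane first (step 25), ten-membered carbocycle second (step 28).

Notation (one line): ring locants follow the name 11-oxabicyclo[8.1.0]undec-4-ene (C1 and C10 oxirane carbons, C4=C5 ring alkene, C6 carbinol carbon, C8 propenyl-bearing carbon); PMBO = (4-methoxyphenyl)methoxy, TBSO = tert-butyldimethylsilyloxy, TBDPSO = tert-butyldiphenylsilyloxy, TESO = triethylsilyloxy.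

## Route

**Aldehyde fragment (steps 1–10)**

Step 1
Reactants: 1 but-3-en-1-ol
Product: 2 1-[(but-3-en-1-yloxy)methyl]-4-methoxybenzene
Conditions: NaH, PMBCl, Bu4NI (cat.), THF/DMF, 0 °C → rt
Reagents that add atoms: 4-methoxybenzyl chloride, COc1ccc(CCl)cc1
Why: Williamson etherification of a primary alkoxide with a benzylic chloride is routine and installs a group that is later removed oxidatively.

Step 2
Reactants: 2 PMB ether of but-3-en-1-ol; 3 (2E)-but-2-enal
Product: 4 (2E)-5-[(4-methoxyphenyl)methoxy]pent-2-enal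
Conditions: second-generation Hoveyda–Grubbs catalyst (3 mol %), 3 (4 equiv), CH2Cl2, 40 °C
Reagents that add atoms: none
Why: Olefin cross-metathesis of a terminal alkene with crotonaldehyde gives the E-enal because the electron-poor partner does not homodimerise and the product equilibrates to E.

Step 3
Reactants: 4 E-enal; 5 dimethyl propanedioate
Product: 6 dimethyl 2-[(3S)-5-(PMBO)-1-oxopentan-3-yl]propanedioate
Conditions: (R)-2-{bis[3,5-bis(trifluoromethyl)phenyl](trimethylsilyloxy)methyl}pyrrolidine (10 mol %), EtOH, 0 °C, 72 h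
Reagents that add atoms: none
Why: Key intermolecular organocatalytic Michael addition: the E-iminium ion of 4 is shielded on one face by the silyloxydiarylmethyl group of the (R)-catalyst, so the malonate adds to the open face of the β-carbon and sets the future C8 centre as 3S (about 90% ee expected for linear enals).

Step 4
Reactants: 6 Michael adduct
Product: 7 dimethyl 2-[(3S)-1,1-dimethoxy-5-(PMBO)pentan-3-yl]propanedioate
Conditions: HC(OMe)3, PPTS (cat.), MeOH, rt
Reagents that add atoms: trimethyl orthoformate, COC(OC)OC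
Why: Acid-catalysed acetalisation with the orthoformate as water scavenger masks the aldehyde (the future C6 carbonyl) against the base, hydride and phosphonate chemistry that follows.

Step 5
Reactants: 7 acetal diester
Product: 8 2-[(3S)-1,1-dimethoxy-5-(PMBO)pentan-3-yl]-3-methoxy-3-oxopropanoic acid (both C2 epimers)
Conditions: KOH (1.05 equiv), MeOH, 0 °C → rt; cold 1 M HCl to pH 4
Reagents that add atoms: potassium hydroxide, [K+].[OH-]
Why: Saponification with one equivalent of hydroxide stops at the half-ester because the carboxylate deactivates the geminal ester, and the new malonate centre is irrelevant since it becomes sp2 in step 6.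

Step 6
Reactants: 8 malonic half-ester
Product: 10 methyl 2-[(3S)-1,1-dimethoxy-5-(PMBO)pentan-3-yl]prop-2-enoate, via Mannich base 9 (not isolated)
Conditions: (CH2O)n, Et2NH, THF, reflux
Reagents that add atoms: formaldehyde (from paraformaldehyde), C=O
Why: Mannich reaction of the malonic half-acid with formaldehyde and diethylamine followed by decarboxylative loss of the amine is the classical route to a 2-substituted acrylate and does not touch the adjacent stereocentre.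

Step 7
Reactants: 10 acrylate
Product: 11 2-[(3S)-1,1-dimethoxy-5-(PMBO)pentan-3-yl]prop-2-en-1-ol
Conditions: i-Bu2AlH (2.5 equiv), CH2Cl2, −78 °C; aq. potassium sodium tartrate
Reagents that add atoms: none
Why: Hydride reduction of the acrylate ester goes 1,2 to the 2-substituted allylic alcohol while acetal and PMB ether are inert.

Step 8
Reactants: 11 allylic alcohol
Product: 12 tert-butyl({2-[(3S)-1,1-dimethoxy-5-(PMBO)pentan-3-yl]prop-2-en-1-yl}oxy)dimethylsilane
Conditions: TBSCl, imidazole, CH2Cl2, 0 °C → rt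
Reagents that add atoms: tert-butyl(chloro)dimethylsilane, CC(C)(C)[Si](C)(C)Cl
Why: Silyl ether protection of the primary alcohol gives a group that survives to step 32 and can then be removed in the presence of TBDPS.

Step 9
Reactants: 12 TBS ether
Product: 13 (3S)-5,5-dimethoxy-3-[3-(TBSO)prop-1-en-2-yl]pentan-1-ol
Conditions: DDQ, CH2Cl2/pH 7 buffer, 0 °C
Reagents that add atoms: none
Why: Oxidative PMB cleavage with DDQ in buffered medium frees only the electron-rich benzyl ether and leaves acetal, TBS ether and the 1,1-disubstituted alkene alone.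

Step 10
Reactants: 13 primary alcohol
Product: 14 (3S)-5,5-dimethoxy-3-[3-(TBSO)prop-1-en-2-yl]pentanal
Conditions: Dess–Martin periodinane, pyridine, CH2Cl2, 0 °C → rt
Reagents that add atoms: none
Why: Dess–Martin oxidation gives the aldehyde under buffered conditions, and the stereocentre is β to the carbonyl so it cannot epimerise.

**Phosphonate fragment (steps 11–19)**

Step 11
Reactants: 15 but-3-yn-1-ol
Product: 16 (but-3-yn-1-yloxy)(tert-butyl)dimethylsilane
Conditions: TBSCl, imidazole, CH2Cl2, rt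
Reagents that add atoms: tert-butyl(chloro)dimethylsilane, CC(C)(C)[Si](C)(C)Cl
Why: Silyl ether protection keeps the hydroxyl out of the acetylide, tin and hydride steps.

Step 12
Reactants: 16 silylated butynol
Product: 18 methyl 5-(TBSO)pent-2-ynoate, via lithium acetylide 17 (not isolated)
Conditions: n-BuLi, THF, −78 °C; ClCO2Me, −78 → 0 °C
Reagents that add atoms: methyl chloroformate, COC(=O)Cl
Why: Deprotonation of the terminal alkyne and C-acylation of the acetylide with a chloroformate is a standard ynoate synthesis.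

Step 13
Reactants: 18 ynoate
Product: 19 methyl (2E)-5-(TBSO)-2-(tributylstannyl)pent-2-enoate
Conditions: Bu3SnH, Pd(PPh3)4 (2 mol %), THF, 0 °C → rt
Reagents that add atoms: tributyltin hydride, CCCC[SnH](CCCC)CCCC
Why: Palladium-catalysed syn-hydrostannation of an ynoate puts tin on the ester-bearing carbon and hydrogen cis to it, which fixes the geometry of the future ring alkene (ester carbon cis to the chain).

Step 14
Reactants: 19 alkenylstannane
Product: 20 methyl (2E)-2-iodo-5-(TBSO)pent-2-enoate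
Conditions: I2, CH2Cl2, 0 °C
Reagents that add atoms: iodine, II
Why: Iododestannylation replaces tin by iodine with retention of alkene geometry.

Step 15
Reactants: 20 iodo enoate
Product: 21 (2E)-2-iodo-5-(TBSO)pent-2-en-1-ol
Conditions: i-Bu2AlH (2.2 equiv), CH2Cl2, −78 °C; aq. potassium sodium tartrate
Reagents that add atoms: none
Why: Hydride reduction of the ester to the allylic alcohol leaves the alkenyl iodide untouched at low temperature.

Step 16
Reactants: 21 iodo allylic alcohol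
Product: 22 tert-butyl{[(3E)-4-iodo-5-(PMBO)pent-3-en-1-yl]oxy}dimethylsilane
Conditions: NaH, PMBCl, Bu4NI (cat.), THF/DMF, 0 °C → rt
Reagents that add atoms: 4-methoxybenzyl chloride, COc1ccc(CCl)cc1
Why: Williamson etherification gives an allylic ether that, unlike an ester, does not eliminate from the alkenylchromium species of step 28.

Step 17
Reactants: 22 bis-ether
Product: 23 (3E)-4-iodo-5-(PMBO)pent-3-en-1-ol
Conditions: CSA (10 mol %), MeOH, 0 °C
Reagents that add atoms: none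
Why: Acid-catalysed methanolysis removes the primary TBS ether while the PMB ether and alkenyl iodide are stable.

Step 18
Reactants: 23 homoallylic alcohol
Product: 24 1-({[(2E)-2,5-diiodopent-2-en-1-yl]oxy}methyl)-4-methoxybenzene
Conditions: PPh3, I2, imidazole, CH2Cl2, 0 °C
Reagents that add atoms: iodine, II
Why: Appel-type iodination converts the primary alcohol to the iodide by SN2 displacement without touching the alkenyl iodide.

Step 19
Reactants: 24 diiodide; 25 methyl 2-[bis(2,2,2-trifluoroethoxy)phosphoryl]acetate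
Product: 26 methyl (5E)-2-[bis(2,2,2-trifluoroethoxy)phosphoryl]-6-iodo-7-(PMBO)hept-5-enoate (racemic at C2)
Conditions: NaH, 25 (1.5 equiv), DMF, 0 → 50 °C
Reagents that add atoms: none
Why: C-alkylation of the stabilised phosphonoacetate anion with the primary iodide (excess 25 limits dialkylation) gives the α-branched Still–Gennari reagent.

**Side-chain acid (steps 20–22)**

Step 20
Reactants: 27 (4R)-4-benzyl-3-propanoyl-1,3-oxazolidin-2-one; 28 acetaldehyde
Product: 30 (4R)-4-benzyl-3-[(2R,3S)-3-hydroxy-2-methylbutanoyl]-1,3-oxazolidin-2-one, via dibutylboron Z-enolate 29 (not isolated)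
Conditions: Bu2BOTf, i-Pr2NEt, CH2Cl2, 0 °C; 28, −78 → 0 °C; pH 7 buffer, MeOH, H2O2
Reagents that add atoms: none
Why: Evans syn aldol: the Z-boron enolate reacts through a Zimmerman–Traxler chair on the face away from the benzyl group, giving the (2R,3S) syn adduct from the (R)-auxiliary.

Step 21
Reactants: 30 aldol adduct
Product: 31 (4R)-4-benzyl-3-[(2R,3S)-2-methyl-3-(TESO)butanoyl]-1,3-oxazolidin-2-one
Conditions: TESCl, imidazole, DMF, 0 °C → rt
Reagents that add atoms: chlorotriethylsilane, CC[Si](Cl)(CC)CC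
Why: Silyl ether protection blocks the β-hydroxyl so the acid can later be coupled without self-acylation.

Step 22
Reactants: 31 silylated imide
Product: 32 (2R,3S)-2-methyl-3-(TESO)butanoic acid
Conditions: LiOH, H2O2, THF/H2O, 0 °C; Na2SO3; 1 M HCl to pH 3
Reagents that add atoms: hydrogen peroxide, OO
Why: Lithium hydroperoxide attacks the exocyclic imide carbonyl selectively (auxiliary cleavage), releasing the acid without epimerisation.

**Union, ring closure and endgame (steps 23–36)**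

Step 23
Reactants: 14 aldehyde; 26 phosphonate
Product: 33 methyl (2Z,5S)-2-[(3E)-4-iodo-5-(PMBO)pent-3-en-1-yl]-7,7-dimethoxy-5-[3-(TBSO)prop-1-en-2-yl]hept-2-enoate
Conditions: 26, KN(SiMe3)2, 18-crown-6, THF, −78 °C; then 14
Reagents that add atoms: none
Why: Still–Gennari variant of the Horner–Wadsworth–Emmons olefination: the trifluoroethyl phosphonate with a dissociated potassium ion eliminates fast from the kinetic adduct and gives the Z-enoate (ester cis to the chain), the geometry needed for the trans-fused oxirane.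

Step 24
Reactants: 33 Z-enoate
Product: 34 (2Z,5S)-2-[(3E)-4-iodo-5-(PMBO)pent-3-en-1-yl]-7,7-dimethoxy-5-[3-(TBSO)prop-1-en-2-yl]hept-2-en-1-ol
Conditions: i-Bu2AlH (3 equiv), CH2Cl2, −78 °C; aq. potassium sodium tartrate
Reagents that add atoms: none
Why: Hydride reduction of the only ester present gives the Z-allylic alcohol without isomerisation.

Step 25
Reactants: 34 Z-allylic alcohol
Product: 35 {(2S,3R)-3-{(2S)-4,4-dimethoxy-2-[3-(TBSO)prop-1-en-2-yl]butyl}-2-[(3E)-4-iodo-5-(PMBO)pent-3-en-1-yl]oxiran-2-yl}methanol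
Conditions: Ti(OiPr)4 (20 mol %), L-(+)-DET (24 mol %), t-BuOOH, 4 Å MS, CH2Cl2, −20 °C
Reagents that add atoms: tert-butyl hydroperoxide, CC(C)(C)OO
Why: Sharpless asymmetric epoxidation: with L-(+)-diethyl tartrate the oxygen is delivered to the face that gives the (2S,3R)-oxirane (C1 and C10 of the target) under reagent control, and only the alkene of the allylic alcohol reacts.

Step 26
Reactants: 35 epoxy alcohol
Product: 36 tert-butyl({(2S,3R)-3-{(2S)-4,4-dimethoxy-2-[3-(TBSO)prop-1-en-2-yl]butyl}-2-[(3E)-4-iodo-5-(PMBO)pent-3-en-1-yl]oxiran-2-yl}methoxy)diphenylsilane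
Conditions: TBDPSCl, imidazole, DMF, 0 °C → rt
Reagents that add atoms: tert-butyl(chloro)diphenylsilane, CC(C)(C)[Si](Cl)(c1ccccc1)c1ccccc1
Why: Silyl ether protection with the most robust silyl group keeps the epoxy alcohol masked until the last step and blocks Payne rearrangement.

Step 27
Reactants: 36 acetal
Product: 37 (3S)-4-{(2R,3S)-3-[(TBDPSO)methyl]-3-[(3E)-4-iodo-5-(PMBO)pent-3-en-1-yl]oxiran-2-yl}-3-[3-(TBSO)prop-1-en-2-yl]butanal
Conditions: PPTS (0.3 equiv), acetone/H2O 10:1, 45 °C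
Reagents that add atoms: water, O
Why: Mild acid-catalysed acetal hydrolysis frees the aldehyde; the oxirane is deactivated toward acid by the adjacent silyloxymethyl group and has no internal nucleophile.

Step 28
Reactants: 37 iodoalkene aldehyde
Product: 38 (1S,4E,6RS,8R,10R)-1-[(TBDPSO)methyl]-5-[(PMBO)methyl]-8-[3-(TBSO)prop-1-en-2-yl]-11-oxabicyclo[8.1.0]undec-4-en-6-ol
Conditions: CrCl2 (10 equiv), NiCl2 (2 mol % of Cr), DMSO/THF 3:1, rt, syringe-pump addition to 0.003 M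
Reagents that add atoms: none
Why: Intramolecular Nozaki–Hiyama–Kishi reaction: the alkenyl iodide becomes an alkenylchromium species that adds only to the aldehyde, with retention of the E geometry, and the C6 carbinol forms as an epimer mixture that steps 29 and 30 converge.

Step 29
Reactants: 38 allylic alcohol (both C6 epimers)
Product: 39 (1S,4E,8S,10R)-1-[(TBDPSO)methyl]-5-[(PMBO)methyl]-8-[3-(TBSO)prop-1-en-2-yl]-11-oxabicyclo[8.1.0]undec-4-en-6-one
Conditions: Dess–Martin periodinane, pyridine, CH2Cl2, 0 °C → rt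
Reagents that add atoms: none
Why: Dess–Martin oxidation of the allylic alcohol removes the uncontrolled centre and gives one enone without affecting oxirane or ethers.

Step 30
Reactants: 39 enone
Product: 40 (1S,4E,6S,8R,10R)-1-[(TBDPSO)methyl]-5-[(PMBO)methyl]-8-[3-(TBSO)prop-1-en-2-yl]-11-oxabicyclo[8.1.0]undec-4-en-6-ol
Conditions: (R)-2-methyl-CBS-oxazaborolidine (1 equiv), catecholborane, toluene, −78 °C
Reagents that add atoms: none
Why: Corey–Bakshi–Shibata reduction: the ketone binds with the α-branched alkenyl group as the large substituent, so the (R)-catalyst delivers hydride to the face that gives the 6S alcohol (1,2-reduction only).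

Step 31
Reactants: 40 (6S)-alcohol
Product: 41 (1S,4E,6S,8R,10R)-1-[(TBDPSO)methyl]-5-[(PMBO)methyl]-8-[3-(TBSO)prop-1-en-2-yl]-11-oxabicyclo[8.1.0]undec-4-en-6-yl 2-methylpropanoate
Conditions: (i-PrCO)2O, DMAP, Et3N, CH2Cl2, 0 °C → rt
Reagents that add atoms: 2-methylpropanoic anhydride, CC(C)C(=O)OC(=O)C(C)C
Why: DMAP-catalysed acylation of the only free hydroxyl installs the isobutyrate with retention at C6.

Step 32
Reactants: 41 isobutyrate
Product: 42 (1S,4E,6S,8R,10R)-1-[(TBDPSO)methyl]-8-(3-hydroxyprop-1-en-2-yl)-5-[(PMBO)methyl]-11-oxabicyclo[8.1.0]undec-4-en-6-yl 2-methylpropanoate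
Conditions: HF·pyridine, pyridine, THF, 0 °C
Reagents that add atoms: none
Why: Fluoride desilylation under buffered conditions removes the primary TBS ether far faster than the TBDPS ether and leaves esters, PMB ether and oxirane intact.

Step 33
Reactants: 42 allylic alcohol
Product: 43 (1S,4E,6S,8R,10R)-8-[3-(acetyloxy)prop-1-en-2-yl]-1-[(TBDPSO)methyl]-5-[(PMBO)methyl]-11-oxabicyclo[8.1.0]undec-4-en-6-yl 2-methylpropanoate
Conditions: Ac2O, pyridine, DMAP (cat.), CH2Cl2, 0 °C → rt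
Reagents that add atoms: acetic anhydride, CC(=O)OC(C)=O
Why: Acetylation of the only free hydroxyl places the acetate on the propenyl side chain.

Step 34
Reactants: 43 acetate
Product: 44 (1S,4E,6S,8R,10R)-8-[3-(acetyloxy)prop-1-en-2-yl]-1-[(TBDPSO)methyl]-5-(hydroxymethyl)-11-oxabicyclo[8.1.0]undec-4-en-6-yl 2-methylpropanoate
Conditions: DDQ, CH2Cl2/pH 7 buffer, 0 °C
Reagents that add atoms: none
Why: Oxidative PMB cleavage under neutral conditions frees the ring CH2OH without the base that would let the neighbouring isobutyrate migrate.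

Step 35
Reactants: 44 primary allylic alcohol; 32 side-chain acid
Product: 45 [(1S,4E,6S,8R,10R)-8-[3-(acetyloxy)prop-1-en-2-yl]-1-[(TBDPSO)methyl]-6-[(2-methylpropanoyl)oxy]-11-oxabicyclo[8.1.0]undec-4-en-5-yl]methyl (2R,3S)-2-methyl-3-(TESO)butanoate
Conditions: 32 (1.5 equiv), EDC·HCl, DMAP, CH2Cl2, 0 °C → rt
Reagents that add atoms: none
Why: Steglich-type carbodiimide esterification acylates the unhindered primary alcohol quickly, and the silylated β-oxygen prevents self-condensation of the acid.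

Step 36
Reactants: 45 bis-silyl ether
Product: 46 [(1S,4E,6S,8R,10R)-8-[3-(acetyloxy)prop-1-en-2-yl]-1-(hydroxymethyl)-6-[(2-methylpropanoyl)oxy]-11-oxabicyclo[8.1.0]undec-4-en-5-yl]methyl (2R,3S)-3-hydroxy-2-methylbutanoate
Conditions: HF·pyridine (excess), pyridine, THF, 0 °C → rt, 24 h
Reagents that add atoms: none
Why: Global fluoride desilylation under buffered, non-basic conditions removes TES and TBDPS without acyl migration, retro-aldol or oxirane opening.

## Compound list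

1 | but-3-en-1-ol | C=CCCO | starting material
2 | 1-[(but-3-en-1-yloxy)methyl]-4-methoxybenzene | C=CCCOCc1ccc(OC)cc1 | intermediate
3 | (2E)-but-2-enal | C/C=C/C=O | starting material
4 | (2E)-5-[(4-methoxyphenyl)methoxy]pent-2-enal | O=C/C=C/CCOCc1ccc(OC)cc1 | intermediate
5 | dimethyl propanedioate | COC(=O)CC(=O)OC | starting material
6 | dimethyl 2-[(3S)-5-(PMBO)-1-oxopentan-3-yl]propanedioate | O=CC[C@H](CCOCc1ccc(OC)cc1)C(C(=O)OC)C(=O)OC | intermediate
7 | dimethyl 2-[(3S)-1,1-dimethoxy-5-(PMBO)pentan-3-yl]propanedioate | COC(OC)C[C@H](CCOCc1ccc(OC)cc1)C(C(=O)OC)C(=O)OC | intermediate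
8 | 2-[(3S)-1,1-dimethoxy-5-(PMBO)pentan-3-yl]-3-methoxy-3-oxopropanoic acid (both C2 epimers) | COC(OC)C[C@H](CCOCc1ccc(OC)cc1)C(C(=O)O)C(=O)OC | intermediate
9 | Mannich base, 2-[(diethylamino)methyl]-2-[(3S)-1,1-dimethoxy-5-(PMBO)pentan-3-yl]-3-methoxy-3-oxopropanoic acid | COC(OC)C[C@H](CCOCc1ccc(OC)cc1)C(CN(CC)CC)(C(=O)O)C(=O)OC | intermediate
10 | methyl 2-[(3S)-1,1-dimethoxy-5-(PMBO)pentan-3-yl]prop-2-enoate | COC(OC)C[C@H](CCOCc1ccc(OC)cc1)C(=C)C(=O)OC | intermediate
11 | 2-[(3S)-1,1-dimethoxy-5-(PMBO)pentan-3-yl]prop-2-en-1-ol | COC(OC)C[C@H](CCOCc1ccc(OC)cc1)C(=C)CO | intermediate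
12 | tert-butyl({2-[(3S)-1,1-dimethoxy-5-(PMBO)pentan-3-yl]prop-2-en-1-yl}oxy)dimethylsilane | COC(OC)C[C@H](CCOCc1ccc(OC)cc1)C(=C)CO[Si](C)(C)C(C)(C)C | intermediate
13 | (3S)-5,5-dimethoxy-3-[3-(TBSO)prop-1-en-2-yl]pentan-1-ol | COC(OC)C[C@H](CCO)C(=C)CO[Si](C)(C)C(C)(C)C | intermediate
14 | (3S)-5,5-dimethoxy-3-[3-(TBSO)prop-1-en-2-yl]pentanal | COC(OC)C[C@H](CC=O)C(=C)CO[Si](C)(C)C(C)(C)C | intermediate
15 | but-3-yn-1-ol | C#CCCO | starting material
16 | (but-3-yn-1-yloxy)(tert-butyl)dimethylsilane | C#CCCO[Si](C)(C)C(C)(C)C | intermediate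
17 | lithium acetylide, [4-(TBSO)but-1-yn-1-yl]lithium | [Li]C#CCCO[Si](C)(C)C(C)(C)C | intermediate
18 | methyl 5-(TBSO)pent-2-ynoate | COC(=O)C#CCCO[Si](C)(C)C(C)(C)C | intermediate
19 | methyl (2E)-5-(TBSO)-2-(tributylstannyl)pent-2-enoate | CCCC[Sn](CCCC)(CCCC)/C(C(=O)OC)=C/CCO[Si](C)(C)C(C)(C)C | intermediate
20 | methyl (2E)-2-iodo-5-(TBSO)pent-2-enoate | I/C(C(=O)OC)=C/CCO[Si](C)(C)C(C)(C)C | intermediate
21 | (2E)-2-iodo-5-(TBSO)pent-2-en-1-ol | I/C(CO)=C/CCO[Si](C)(C)C(C)(C)C | intermediate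
22 | tert-butyl{[(3E)-4-iodo-5-(PMBO)pent-3-en-1-yl]oxy}dimethylsilane | I/C(COCc1ccc(OC)cc1)=C/CCO[Si](C)(C)C(C)(C)C | intermediate
23 | (3E)-4-iodo-5-(PMBO)pent-3-en-1-ol | I/C(COCc1ccc(OC)cc1)=C/CCO | intermediate
24 | 1-({[(2E)-2,5-diiodopent-2-en-1-yl]oxy}methyl)-4-methoxybenzene | I/C(COCc1ccc(OC)cc1)=C/CCI | intermediate
25 | methyl 2-[bis(2,2,2-trifluoroethoxy)phosphoryl]acetate | COC(=O)CP(=O)(OCC(F)(F)F)OCC(F)(F)F | starting material
26 | methyl (5E)-2-[bis(2,2,2-trifluoroethoxy)phosphoryl]-6-iodo-7-(PMBO)hept-5-enoate (racemic at C2) | I/C(COCc1ccc(OC)cc1)=C/CCC(C(=O)OC)P(=O)(OCC(F)(F)F)OCC(F)(F)F | intermediate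
27 | (4R)-4-benzyl-3-propanoyl-1,3-oxazolidin-2-one | CCC(=O)N1[C@H](Cc2ccccc2)COC1=O | starting material
28 | acetaldehyde | CC=O | starting material
29 | dibutylboron Z-enolate of 27 | C/C=C(\OB(CCCC)CCCC)N1[C@H](Cc2ccccc2)COC1=O | intermediate
30 | (4R)-4-benzyl-3-[(2R,3S)-3-hydroxy-2-methylbutanoyl]-1,3-oxazolidin-2-one | O=C1OC[C@@H](Cc2ccccc2)N1C(=O)[C@H](C)[C@H](C)O | intermediate
31 | (4R)-4-benzyl-3-[(2R,3S)-2-methyl-3-(TESO)butanoyl]-1,3-oxazolidin-2-one | O=C1OC[C@@H](Cc2ccccc2)N1C(=O)[C@H](C)[C@H](C)O[Si](CC)(CC)CC | intermediate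
32 | (2R,3S)-2-methyl-3-(TESO)butanoic acid | OC(=O)[C@H](C)[C@H](C)O[Si](CC)(CC)CC | intermediate
33 | methyl (2Z,5S)-2-[(3E)-4-iodo-5-(PMBO)pent-3-en-1-yl]-7,7-dimethoxy-5-[3-(TBSO)prop-1-en-2-yl]hept-2-enoate | I/C(COCc1ccc(OC)cc1)=C/CC/C(C(=O)OC)=C/C[C@H](C(=C)CO[Si](C)(C)C(C)(C)C)CC(OC)OC | intermediate
34 | (2Z,5S)-2-[(3E)-4-iodo-5-(PMBO)pent-3-en-1-yl]-7,7-dimethoxy-5-[3-(TBSO)prop-1-en-2-yl]hept-2-en-1-ol | I/C(COCc1ccc(OC)cc1)=C/CC/C(CO)=C/C[C@H](C(=C)CO[Si](C)(C)C(C)(C)C)CC(OC)OC | intermediate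
35 | {(2S,3R)-3-{(2S)-4,4-dimethoxy-2-[3-(TBSO)prop-1-en-2-yl]butyl}-2-[(3E)-4-iodo-5-(PMBO)pent-3-en-1-yl]oxiran-2-yl}methanol | I/C(COCc1ccc(OC)cc1)=C/CC[C@@]1(CO)O[C@@H]1C[C@H](C(=C)CO[Si](C)(C)C(C)(C)C)CC(OC)OC | intermediate
36 | tert-butyl({(2S,3R)-3-{(2S)-4,4-dimethoxy-2-[3-(TBSO)prop-1-en-2-yl]butyl}-2-[(3E)-4-iodo-5-(PMBO)pent-3-en-1-yl]oxiran-2-yl}methoxy)diphenylsilane | I/C(COCc1ccc(OC)cc1)=C/CC[C@@]1(CO[Si](c2ccccc2)(c2ccccc2)C(C)(C)C)O[C@@H]1C[C@H](C(=C)CO[Si](C)(C)C(C)(C)C)CC(OC)OC | intermediate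
37 | (3S)-4-{(2R,3S)-3-[(TBDPSO)methyl]-3-[(3E)-4-iodo-5-(PMBO)pent-3-en-1-yl]oxiran-2-yl}-3-[3-(TBSO)prop-1-en-2-yl]butanal | I/C(COCc1ccc(OC)cc1)=C/CC[C@@]1(CO[Si](c2ccccc2)(c2ccccc2)C(C)(C)C)O[C@@H]1C[C@H](C(=C)CO[Si](C)(C)C(C)(C)C)CC=O | intermediate
38 | (1S,4E,6RS,8R,10R)-1-[(TBDPSO)methyl]-5-[(PMBO)methyl]-8-[3-(TBSO)prop-1-en-2-yl]-11-oxabicyclo[8.1.0]undec-4-en-6-ol | C=C(CO[Si](C)(C)C(C)(C)C)[C@@H]1CC(O)/C(COCc3ccc(OC)cc3)=C/CC[C@@]2(CO[Si](c4ccccc4)(c5ccccc5)C(C)(C)C)O[C@@H]2C1 | intermediate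
39 | (1S,4E,8S,10R)-1-[(TBDPSO)methyl]-5-[(PMBO)methyl]-8-[3-(TBSO)prop-1-en-2-yl]-11-oxabicyclo[8.1.0]undec-4-en-6-one | C=C(CO[Si](C)(C)C(C)(C)C)[C@@H]1CC(=O)/C(COCc3ccc(OC)cc3)=C/CC[C@@]2(CO[Si](c4ccccc4)(c5ccccc5)C(C)(C)C)O[C@@H]2C1 | intermediate
40 | (1S,4E,6S,8R,10R)-1-[(TBDPSO)methyl]-5-[(PMBO)methyl]-8-[3-(TBSO)prop-1-en-2-yl]-11-oxabicyclo[8.1.0]undec-4-en-6-ol | C=C(CO[Si](C)(C)C(C)(C)C)[C@@H]1C[C@H](O)/C(COCc3ccc(OC)cc3)=C/CC[C@@]2(CO[Si](c4ccccc4)(c5ccccc5)C(C)(C)C)O[C@@H]2C1 | intermediate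
41 | (1S,4E,6S,8R,10R)-1-[(TBDPSO)methyl]-5-[(PMBO)methyl]-8-[3-(TBSO)prop-1-en-2-yl]-11-oxabicyclo[8.1.0]undec-4-en-6-yl 2-methylpropanoate | C=C(CO[Si](C)(C)C(C)(C)C)[C@@H]1C[C@H](OC(=O)C(C)C)/C(COCc3ccc(OC)cc3)=C/CC[C@@]2(CO[Si](c4ccccc4)(c5ccccc5)C(C)(C)C)O[C@@H]2C1 | intermediate
42 | (1S,4E,6S,8R,10R)-1-[(TBDPSO)methyl]-8-(3-hydroxyprop-1-en-2-yl)-5-[(PMBO)methyl]-11-oxabicyclo[8.1.0]undec-4-en-6-yl 2-methylpropanoate | C=C(CO)[C@@H]1C[C@H](OC(=O)C(C)C)/C(COCc3ccc(OC)cc3)=C/CC[C@@]2(CO[Si](c4ccccc4)(c5ccccc5)C(C)(C)C)O[C@@H]2C1 | intermediate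
43 | (1S,4E,6S,8R,10R)-8-[3-(acetyloxy)prop-1-en-2-yl]-1-[(TBDPSO)methyl]-5-[(PMBO)methyl]-11-oxabicyclo[8.1.0]undec-4-en-6-yl 2-methylpropanoate | C=C(COC(C)=O)[C@@H]1C[C@H](OC(=O)C(C)C)/C(COCc3ccc(OC)cc3)=C/CC[C@@]2(CO[Si](c4ccccc4)(c5ccccc5)C(C)(C)C)O[C@@H]2C1 | intermediate
44 | (1S,4E,6S,8R,10R)-8-[3-(acetyloxy)prop-1-en-2-yl]-1-[(TBDPSO)methyl]-5-(hydroxymethyl)-11-oxabicyclo[8.1.0]undec-4-en-6-yl 2-methylpropanoate | C=C(COC(C)=O)[C@@H]1C[C@H](OC(=O)C(C)C)/C(CO)=C/CC[C@@]2(CO[Si](c4ccccc4)(c5ccccc5)C(C)(C)C)O[C@@H]2C1 | intermediate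
45 | [(1S,4E,6S,8R,10R)-8-[3-(acetyloxy)prop-1-en-2-yl]-1-[(TBDPSO)methyl]-6-[(2-methylpropanoyl)oxy]-11-oxabicyclo[8.1.0]undec-4-en-5-yl]methyl (2R,3S)-2-methyl-3-(TESO)butanoate | C=C(COC(C)=O)[C@@H]1C[C@H](OC(=O)C(C)C)/C(COC(=O)[C@H](C)[C@H](C)O[Si](CC)(CC)CC)=C/CC[C@@]2(CO[Si](c4ccccc4)(c5ccccc5)C(C)(C)C)O[C@@H]2C1 | intermediate
46 | [(1S,4E,6S,8R,10R)-8-[3-(acetyloxy)prop-1-en-2-yl]-1-(hydroxymethyl)-6-[(2-methylpropanoyl)oxy]-11-oxabicyclo[8.1.0]undec-4-en-5-yl]methyl (2R,3S)-3-hydroxy-2-methylbutanoate | C=C(COC(C)=O)[C@@H]1C[C@H](OC(=O)C(C)C)/C(COC(=O)[C@H](C)[C@H](C)O)=C/CC[C@@]2(CO)O[C@@H]2C1 | target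

## Step count and risks

Total steps: 36. Longest linear sequence: 24 (steps 1–10, then 23–36).

The three steps most likely to fail are 27, 28 and 30.

**Step 27 (acetal hydrolysis beside the oxirane and the allylic TBS ether).** The acid may open the oxirane or strip the TBS group. Fallback: free the aldehyde before the oxirane exists. It sets out from 34. PPTS in wet acetone hydrolyses the acetal to the hydroxy aldehyde (3S,5Z,9E)-6-(hydroxymethyl)-10-iodo-11-(PMBO)-3-[3-(TBSO)prop-1-en-2-yl]undeca-5,9-dienal F1. Sharpless epoxidation of F1 (Ti(OiPr)4, L-(+)-DET, t-BuOOH, −20 °C; the titanium tartrate system tolerates aldehydes) gives the epoxy alcohol aldehyde (3S)-4-{(2R,3S)-3-(hydroxymethyl)-3-[(3E)-4-iodo-5-(PMBO)pent-3-en-1-yl]oxiran-2-yl}-3-[3-(TBSO)prop-1-en-2-yl]butanal F2. Silylation of F2 with TBDPSCl and imidazole gives 37, where the route is rejoined; steps 25–27 are replaced.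

**Step 28 (closure of the strained ten-membered ring).** Oligomers or reduction of the iodide may win over cyclisation. Fallback: close the same bond by anionic acylation instead of chromium-mediated addition. It sets out from 37. Pinnick oxidation (NaClO2, NaH2PO4, 2-methylbut-2-ene, t-BuOH/H2O) gives the carboxylic acid (3S)-4-{(2R,3S)-3-[(TBDPSO)methyl]-3-[(3E)-4-iodo-5-(PMBO)pent-3-en-1-yl]oxiran-2-yl}-3-[3-(TBSO)prop-1-en-2-yl]butanoic acid F3. Coupling with MeNHOMe·HCl (EDC·HCl, i-Pr2NEt) gives the Weinreb amide (3S)-N-methoxy-N-methyl-4-{(2R,3S)-3-[(TBDPSO)methyl]-3-[(3E)-4-iodo-5-(PMBO)pent-3-en-1-yl]oxiran-2-yl}-3-[3-(TBSO)prop-1-en-2-yl]butanamide F4. Slow addition of F4 to t-BuLi (2.1 equiv) in THF at −100 °C under high dilution effects iodine–lithium exchange, and the alkenyllithium acylates itself on the amide (Parham-type cycloacylation). This gives enone 39 directly, where the route is rejoined; steps 28 and 29 are bypassed. The seco compound carries no ester at this stage, so the organolithium is tolerated.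

**Step 30 (hydride face selectivity on the ring enone).** The ring conformation may override the catalyst. Fallback: accept the wrong epimer and invert it while esterifying. It sets out from 39. Luche reduction (NaBH4, CeCl3·7H2O, MeOH, −78 °C) under substrate control, or the CBS reduction if it errs, gives the epimeric alcohol (1S,4E,6R,8R,10R)-1-[(TBDPSO)methyl]-5-[(PMBO)methyl]-8-[3-(TBSO)prop-1-en-2-yl]-11-oxabicyclo[8.1.0]undec-4-en-6-ol F5. Mitsunobu esterification of F5 with 2-methylpropanoic acid (PPh3, DIAD, toluene, 0 °C) inverts C6 and gives 41, where the route is rejoined; step 31 is skipped.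

## Further compounds

F1 | step 27 | (3S,5Z,9E)-6-(hydroxymethyl)-10-iodo-11-(PMBO)-3-[3-(TBSO)prop-1-en-2-yl]undeca-5,9-dienal | I/C(COCc1ccc(OC)cc1)=C/CC/C(CO)=C/C[C@H](C(=C)CO[Si](C)(C)C(C)(C)C)CC=O
F2 | step 27 | (3S)-4-{(2R,3S)-3-(hydroxymethyl)-3-[(3E)-4-iodo-5-(PMBO)pent-3-en-1-yl]oxiran-2-yl}-3-[3-(TBSO)prop-1-en-2-yl]butanal | I/C(COCc1ccc(OC)cc1)=C/CC[C@@]1(CO)O[C@@H]1C[C@H](C(=C)CO[Si](C)(C)C(C)(C)C)CC=O
F3 | step 28 | (3S)-4-{(2R,3S)-3-[(TBDPSO)methyl]-3-[(3E)-4-iodo-5-(PMBO)pent-3-en-1-yl]oxiran-2-yl}-3-[3-(TBSO)prop-1-en-2-yl]butanoic acid | I/C(COCc1ccc(OC)cc1)=C/CC[C@@]1(CO[Si](c2ccccc2)(c2ccccc2)C(C)(C)C)O[C@@H]1C[C@H](C(=C)CO[Si](C)(C)C(C)(C)C)CC(=O)O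
F4 | step 28 | (3S)-N-methoxy-N-methyl-4-{(2R,3S)-3-[(TBDPSO)methyl]-3-[(3E)-4-iodo-5-(PMBO)pent-3-en-1-yl]oxiran-2-yl}-3-[3-(TBSO)prop-1-en-2-yl]butanamide | I/C(COCc1ccc(OC)cc1)=C/CC[C@@]1(CO[Si](c2ccccc2)(c2ccccc2)C(C)(C)C)O[C@@H]1C[C@H](C(=C)CO[Si](C)(C)C(C)(C)C)CC(=O)N(C)OC
F5 | step 30 | (1S,4E,6R,8R,10R)-1-[(TBDPSO)methyl]-5-[(PMBO)methyl]-8-[3-(TBSO)prop-1-en-2-yl]-11-oxabicyclo[8.1.0]undec-4-en-6-ol | C=C(CO[Si](C)(C)C(C)(C)C)[C@@H]1C[C@@H](O)/C(COCc3ccc(OC)cc3)=C/CC[C@@]2(CO[Si](c4ccccc4)(c5ccccc5)C(C)(C)C)O[C@@H]2C1
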